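| flask | X | remark | time |
|---|---|---|---|
| birch | 0.050 M | run made earlier |  |
| cedar | 0.075 M | run made earlier |  |
| flask | 0.10 M |  | 1.5 h |

| run | time / min | X / % | L / % | Z / % |
|---|---|---|---|---|
| birch | 6.00 | 84.3 | 4.0 | 8.2 |
| birch | 8.00 | 81.9 | 4.7 | 6.9 |
| birch | 12.0 | 82.0 | 4.8 | 12.5 |
| birch | 20.0 | 80.0 | 5.4 | 10.8 |
| birch | 30.0 | 79.5 | 4.9 | 10.0 |
| birch | 50.0 | 79.6 | 6.0 | 11.1 |
| birch | 80.0 | 78.9 | 4.6 | 11.3 |
| cedar | 4.00 | 92.3 | 0.8 | 2.2 |
| cedar | 12.0 | 85.8 | 1.6 | 7.3 |
| cedar | 20.0 | 87.7 | 2.6 | 7.0 |
| cedar | 30.0 | 85.6 | 2.5 | 6.7 |
| cedar | 40.0 | 87.4 | 2.2 | 8.1 |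
| cedar | 60.0 | 85.3 | 4.5 | 6.6 |
| cedar | 80.0 | 85.1 | 3.9 | 6.4 |

(each reading ± 1 percentage point)

- solid, in amounts per volume of the solution: X
- at the start none of X is in solution
- what has only dissolved of X counts as not reacted
- the reaction counts as stopped when no species that holds the X changes by six tenths of a point or more over the second half of the time
- Z means what is dissolved; the solid is not counted in it

- the state of affairs at 1.5 h: stopped, and by what, or still going (for what has run out or reacted, a solid counts together with what of it has only dissolved) (all of X has reacted / it is still moving / forward and back rates have come level)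
- part of the X that has turned into other species by 1.5 h (what has only dissolved does not count)
- amount of L at 1.5 h, in percent of the X charged
- amount of Z at 1.5 h, in percent of the X charged
- amount of E at 1.5 h, in percent of the X charged

If I turned the percentages of birch and cedar into concentrations, the two runs stopped looking different. I took the readings as level from 20.0 min on and replaced each curve by its mean. What stood in neither X nor Z, that is [L]+[E], then came to 4.85 mM in birch and 5.11 mM in cedar, although cedar held 1.50 times the charge. I carried the mean of these two, the reacted level 4.98 mM. The two means differed by 0.260 mM, and I took that as the error of the averaging, which on the charge of the flask is 0.26 percentage points.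

My bench rule for these runs was that, while solid stands, the reacted level keeps its concentration, so its percentage goes as one over the charge. For the flask at 0.10 M that gave 4.98% converted.

The rule stops working where the curve is not yet level. Cedar read Z at 2.2% after 4.00 min, before it reached its plateau, so the early stretch is the one to watch. The flask's 1.5 h is 4.50 times the 20.0 min at which I began averaging, so I expected it to lie past that border. The rule also needs solid, and birch, the smaller charge, still read X at 78.9% at its last reading.

The forecast said forward and back rates have come level, with 5.4% converted, L at 2.7%, Z at 5.3% and E at 2.7%, on the ground that “Z is therefore pinned at solubility”. Its conversion stood above my 4.98%.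

The flask gave 5.09% converted, with L at 2.60%, Z at 4.90% and E at 2.49%: forward and back rates have come level, the state called equilibrium. Left until 15.0 h, it still stood at 5.09%. Its reacted level was 5.09 mM, against my 4.98 mM.

    X ⇌ Z, rate k1*(cs1 - [Z]) while solid is left; crystals form when [Z] > cs1 (solubility = 4.90 mM, k = 0.00831 s⁻¹)
    Z ⇌ L (K = 0.530, k = 0.0166 s⁻¹)
    L ⇌ E (K = 0.960, k = 0.0311 s⁻¹)
    E ⇌ Z (k = 0.00935 s⁻¹)

With 0.040 M of X, the reacted level gave 12.5% of that charge. The computed neighbour flask reached 12.7%.

The readings come from a simulation with constants of no real substance, and the scatter is random.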